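## The problem

The target (21) consists of two 1,3,5-trisubstituted benzene rings that are neither fused nor directly bonded but sit at the two ends of an unbranched fourteen-carbon chain, which, counted from ring A, holds seven methylenes, an E double bond between C8 and C9, and five methylenes before ring B. There is no stereocenter, so the only stereochemical task is the alkene geometry, and because an isolated 1,2-dialkyl alkene has no neighbour that could steer or later correct it, the geometry must come from a stereospecific reaction and its position from the way the unequal arms are assembled. The rings differ by one methyl group: ring B is a free resorcinol, ring A carries a methyl ether at C3 and a free phenol at C5. These two oxygens are equivalent in any symmetrical 5-alkylresorcinol and cannot be told apart by simple methylation. The alkene rules out hydrogenolysis (hence benzyl ethers) and halogenating or strongly oxidizing aromatization conditions, and the electron-rich phenols are prone to oxidation and to attack by carbon electrophiles, so ring B should stay masked until the last step. The key step rests on the polyketide pattern of ring A: the chain-bearing carbon C1 and the oxygen-bearing carbons C3 and C5 alternate with three CH carbons, as in a tetraketide in which C1 is the starter-acyl carbonyl carbon and C6 once carried the carboxyl group. A ring A closed this way is formed with one oxygen tied to that carboxyl group and the other free, so the two oxygens are differentiated at the moment the ring forms.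

## Retrosynthesis

The final step should only unmask ring B. Cutting the two aryl O–CH2 bonds of the methoxymethyl acetals leads from 21 back to 20. These acetals are preferred to benzyl ethers, whose hydrogenolysis would saturate C8=C9, and to silyl ethers, which could be lost in the basic steps and would then expose ring B to the methylation meant for ring A. They tolerate organolithium reagents, dissolving metal, zerovalent palladium and hot alkali, and leave under acid catalysis in an alcohol. The forward reaction has to spare the methyl ether and the alkene and keep the released one-carbon electrophile away from the resorcinol carbons.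

Ring A of 20 is then given back a carboxyl group at C6, the carbon between the chain and the free hydroxyl. The aryl–CO2H bond is reconnected to give salicylic acid 19, the carboxyl and the neighbouring phenol are tied together as the six-membered acetonide ester 18, and the O–CH3 bond is cut to reveal phenol 17. Compared with monomethylation of a symmetrical 5-alkylresorcinol this is longer, but it removes all statistics: in 17 one ring A oxygen is locked in the heterocycle and the other is the only free hydroxyl in the molecule. The forward sequence asks for an O-methylation, an alkaline hydrolysis that is harmless to the acetals of ring B, and a thermal loss of the carboxyl group. The last is easy because the carboxyl sits between an ortho hydroxyl and an ortho alkyl group and opposite a methoxyl.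

The central cut opens ring A of 17 between C5, the chain-bearing carbon, and C4a, the carbon that carries the carbonyl group. In the reverse sense C5 becomes a ketone and the ring unfolds into the side chain of diketo-dioxinone 15, whose dioxinone still holds the future C4a, C8a and the lactone carbon. Of the six ring bonds this is the one a polyketide synthase forms, and the only one whose formation leaves the two ring oxygens different. Cutting on the other side of the carboxyl-bearing carbon would correspond to a Claisen closure and lead to an acylphloroglucinol. The precursor has no ring A, no stereocenter and one C–C bond less. The forward reaction is asked for an intramolecular aldol addition through racemic adduct 16 and a dehydration, under conditions mild enough for the acetals and the alkene.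

15 is cut between C3 and C4 of its side chain, the bond between the central methylene and the chain ketone. This Claisen-type disconnection gives the dianion 14 of keto-dioxinone 12 and an acyl donor, imidazolide 13, made in the flask from acid 9. The neighbouring cut between C1 and C2 would need a β-keto acyl donor that enolizes and self-condenses, whereas the chosen cut places the whole long chain in a plain carboxylic acid. 12 comes from commercial dioxinone 10 by acylation of its dienolate 11 with a two-carbon acyl donor. The forward reaction must acylate 14 at its terminal carbon and cope with the acidity of the product.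

In acid 9 the only remaining problem is the E alkene. It is traced to the alkyne of 8 without cutting a carbon–carbon bond. A dissolving-metal reduction gives the trans alkene stereospecifically, where olefination or cross-metathesis between two unbranched alkyl partners would give E/Z mixtures that are hard to separate in a long-chain lipid. The forward step must leave the carboxylate and the electron-rich arene alone.

8 is cut at the C10–C11 bond between the alkyne and the five-methylene arm. The pieces are the dianion 7 of commercial dec-9-ynoic acid 6 and bromide 5. Acid 6 already holds the seven methylenes and the carboxyl carbon that will become the chain-bearing carbon of ring A. The cut on the other side of the alkyne would need two partners that are not commercial. The forward reaction is a C-alkylation of an acetylide in the presence of a carboxylate.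

5 is cut at the aryl–CH2 bond. A meta,meta-dioxygenated arene cannot be alkylated at this position by electrophilic substitution, and an aryllithium flanked by acetal oxygens could scramble by ortho-metalation. The bond is therefore made by cross-coupling of aryl bromide 2 with alkylborane 4, formed in the flask from 5-bromopent-1-ene 3. 2 is the bis-acetal of commercial 5-bromobenzene-1,3-diol 1. The coupling must distinguish the aryl bromide from the primary alkyl bromide that is carried through.

## Roads not taken

Alternative 1: The chain would be cut on both sides of the C8–C9 unit, so that acetylene A3 serves as a two-carbon linchpin between the ring A bromide 1-(7-bromoheptyl)-3-methoxy-5-(methoxymethoxy)benzene A2 and the ring B bromide 5. In the forward direction monometalated A3 would be alkylated with A2, metalated again in the same flask and alkylated with 5 to give the diarylalkyne A1. Trans reduction of A1 and acid would then finish 21.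
- Merits: it is the most convergent plan, forms two C(sp)–C(sp3) bonds in one pot, builds no ring, and would very probably have a shorter longest linear sequence than the chosen plan.
- Weak points: it leaves the real problem of ring A unsolved. A2 can only be reached through a statistical monomethylation of 1 followed by a separation. The one-pot double alkylation of A3 must suppress symmetric dialkylation through acetylide equilibration. Two separate alkylborane couplings are needed for the two bromides A2 and 5. The dissolving-metal step on A1 would see three aryl ethers.
- Comparison: in step count and convergence this road is better. The chosen plan sets against it a ring A whose oxygen pattern is fixed by construction, with no statistical step and no isomer separation, and pays with a longer sequence and three steps to remove the carboxyl group.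

Alternative 2: Ring B would be disconnected at two ring bonds and carried as a cyclohexane-1,3-dione. In the forward direction an alkoxide base would add dimethyl malonate A6 to the β-carbon of the enone (3E,10E)-18-(3-hydroxy-5-methoxyphenyl)octadeca-3,10-dien-2-one A5 and close the ring by Claisen condensation of the methyl ketone of A5 onto one ester group of A6. Hydrolysis and decarboxylation in the same pot would give dione A4, which would be dehydrogenated to the resorcinol at the end.
- Merits: it is a robust classical resorcinol synthesis, A6 is a cheap bulk reagent, two bonds and a ring are formed in one operation, and the dione of A4 serves as its own protecting group for ring B. In ring-forming economy it is better than the chosen plan.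
- Weak points: dehydrogenation of A4 needs halogenation–elimination or a hot noble-metal catalyst. The first would attack the alkene and the electron-rich ring A, the second can migrate or saturate the alkene. The effort is also spent on the ring that needs no differentiation, since A5 must already carry the monomethylated ring A, and A5 itself needs an aldehyde and an olefination after the E alkene is in place.
- Comparison: the chosen plan forms its arene at the correct oxidation level by loss of water alone and uses the ring-forming step to differentiate the ring A oxygens.

Alternative 3: Ring A would be cut at two bonds and assembled by a Danheiser benzannulation. Heating 3-[(E)-14-[3,5-bis(triisopropylsilyloxy)phenyl]tetradec-8-enyl]cyclobut-2-en-1-one A8 with an excess of methoxyethyne A9 would open the four-membered ring to a vinylketene, add the alkyne, open again and close by 6π electrocyclization to phenol A7. Desilylation of A7 would then give 21.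
- Merits: the oxygen pattern is built in, since the phenol comes from the ketone of A8 and the methyl ether from A9. There is no carboxyl group to remove, so the endgame is about three steps shorter than in the chosen plan, and the conditions are neutral and harmless to the alkene. On these points this road is better.
- Weak points: A8 is a sensitive 3-monosubstituted cyclobutenone that needs a long-chain organometallic or a ketene cycloaddition on a substrate already carrying the alkene and ring B, which forces silyl protection. A9 is volatile and unstable and must be prepared and used in excess.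
- Comparison: the chosen plan sets against the shorter endgame bench-stable commercial reagents, a ring closure at room temperature, and a precursor that is reached from a simple carboxylic acid.

Key step: step 7

Remark: chain locants C1 to C14 are counted from ring A; side-chain locants of 15 and ring locants of 16 to 18 follow the names in the compound list.

## Route

Step 1
Reactants: 1 5-bromobenzene-1,3-diol
Product: 2 1-bromo-3,5-bis(methoxymethoxy)benzene
Conditions: NaH (2.4 equiv), MOMCl (2.4 equiv), DMF, 0 °C to rt
Reagents that add atoms: chloromethyl methyl ether (MOMCl), COCCl
Why: Williamson-type O-alkylation of both phenoxides with a reactive α-chloro ether; the aryl bromide is inert to NaH in DMF.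

Step 2
Reactants: 2 1-bromo-3,5-bis(methoxymethoxy)benzene; 3 5-bromopent-1-ene
Product: 5 1-(5-bromopentyl)-3,5-bis(methoxymethoxy)benzene, via 9-(5-bromopentyl)-9-borabicyclo[3.3.1]nonane 4 (not isolated)
Conditions: 3, 9-BBN, THF, 0 °C to rt; then 2, PdCl2(dppf) (cat.), K3PO4 (aq), DMF, 50 °C
Reagents that add atoms: none
Why: Anti-Markovnikov hydroboration followed by B-alkyl Suzuki–Miyaura coupling; the diphosphine complex of zerovalent palladium inserts into the aryl C–Br bond far faster than into the unactivated primary C–Br bond, which is kept for step 3.

Step 3
Reactants: 6 dec-9-ynoic acid; 5 1-(5-bromopentyl)-3,5-bis(methoxymethoxy)benzene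
Product: 8 15-[3,5-bis(methoxymethoxy)phenyl]pentadec-9-ynoic acid, via dilithium dec-9-ynoate acetylide 7 (not isolated)
Conditions: 6 (1.3 equiv), n-BuLi (2.1 equiv per 6), THF/DMPU, −78 to 0 °C; then 5, 0 °C to rt; cold dilute HCl to pH 3
Reagents that add atoms: none
Why: Alkylation of a carboxylate–acetylide dianion: the acetylide carbon displaces the primary bromide by SN2 while the lithium carboxylate is too weak a nucleophile to compete, and the acetals are inert to the acetylide.

Step 4
Reactants: 8 15-[3,5-bis(methoxymethoxy)phenyl]pentadec-9-ynoic acid
Product: 9 (E)-15-[3,5-bis(methoxymethoxy)phenyl]pentadec-9-enoic acid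
Conditions: Li (6 equiv), NH3(l)/THF, −40 °C; solid NH4Cl; cold dilute HCl to pH 3
Reagents that add atoms: none
Why: Dissolving-metal reduction of an internal alkyne: stepwise electron transfer and protonation through the more stable trans vinyl radical and anion sets the E geometry. The carboxylate is not reduced, and without an alcohol as proton source the electron-rich arene should stay intact.

Step 5
Reactants: 10 2,2,6-trimethyl-1,3-dioxin-4-one
Product: 12 2,2-dimethyl-6-(2-oxopropyl)-1,3-dioxin-4-one, via dioxinone lithium dienolate 11 (not isolated)
Conditions: LiN(SiMe3)2 (1 equiv), THF, −78 °C; then AcCl (0.5 equiv), −78 °C; cold dilute HCl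
Reagents that add atoms: acetyl chloride, CC(=O)Cl
Why: Vinylogous Claisen C-acylation of the dioxinone dienolate at its γ-carbon; two equivalents of dienolate per acyl chloride are used because the more acidic product consumes one of them, and the regenerated 10 is recovered.

Step 6
Reactants: 9 (E)-15-[3,5-bis(methoxymethoxy)phenyl]pentadec-9-enoic acid; 12 2,2-dimethyl-6-(2-oxopropyl)-1,3-dioxin-4-one
Product: 15 6-[(E)-18-[3,5-bis(methoxymethoxy)phenyl]-2,4-dioxooctadec-12-enyl]-2,2-dimethyl-1,3-dioxin-4-one, via N-acylimidazole 13 (not isolated), via keto-dioxinone dilithium dianion 14 (not isolated)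
Conditions: 9, CDI (1.05 equiv), THF, rt; separately 12 (3.5 equiv), LiN(iPr)2 (2.05 equiv per 12), THF, −78 °C; solution of 13 added to 14, −78 to −40 °C; cold dilute HCl to pH 3
Reagents that add atoms: none
Why: Crossed Claisen acylation of a 1,3-dicarbonyl-type dianion at its more basic terminal carbon by an acyl imidazole, a known way to 3,5-dioxo chains. The excess of 14 absorbs the protons of the imidazole released on activation and of the acidic product, and the product enolate does not add a second acyl group.

Step 7
Reactants: 15 6-[(E)-18-[3,5-bis(methoxymethoxy)phenyl]-2,4-dioxooctadec-12-enyl]-2,2-dimethyl-1,3-dioxin-4-one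
Product: 17 5-[(E)-14-[3,5-bis(methoxymethoxy)phenyl]tetradec-8-enyl]-7-hydroxy-2,2-dimethyl-1,3-benzodioxin-4-one, via racemic aldol adduct 16 (not isolated)
Conditions: Et3N (2 equiv), CH2Cl2, rt; then AcOH, rt
Reagents that add atoms: none
Why: Triethylamine removes a proton from C1 of the side chain, the methylene flanked by dioxinone C6 and the C2 ketone, and the cross-conjugated dienolate carries its charge to dioxinone C5. C5 adds to the C4 ketone of the side chain to give tertiary alcohol 16; E1cB loss of water and enolization of the remaining C2 ketone give the arene, and acetic acid completes the dehydration and protonates the phenoxide. The closest known reaction type is the amine-promoted aldol aromatization of diketo-dioxinones to acetonide-protected resorcylates, which copies polyketide cyclization. The one ring is closed in a 6-(enolendo)-exo-trig mode, since C1, C6 and C5 of the dienolate all lie inside the new ring and the attacked carbonyl oxygen lies outside. 17 has no stereocenter; the carbinol carbon of 16 forms without control and is erased on dehydration. The step needs aldol closure to win over Claisen closure and pyranone formation: the intact dioxinone holds the lactone carbonyl and the side chain trans across C5=C6, so the central methylene cannot reach the carboxyl carbon, and at room temperature the dioxinone does not fragment to the acylketene that leads to pyranones. The chain ketone is the only electrophile that C5 can reach through a six-membered transition state, so one regioisomer is expected, with the C7 hydroxyl free and the other ring oxygen in the acetonide. The remote E alkene and the acetals of ring B are inert to the amine and to acetic acid.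

Step 8
Reactants: 17 5-[(E)-14-[3,5-bis(methoxymethoxy)phenyl]tetradec-8-enyl]-7-hydroxy-2,2-dimethyl-1,3-benzodioxin-4-one
Product: 18 5-[(E)-14-[3,5-bis(methoxymethoxy)phenyl]tetradec-8-enyl]-7-methoxy-2,2-dimethyl-1,3-benzodioxin-4-one
Conditions: MeI, K2CO3, acetone, rt
Reagents that add atoms: iodomethane, CI
Why: Williamson O-methylation of the only free hydroxyl, which is para to the carbonyl and therefore acidic enough for carbonate; the second ring A oxygen is locked in the acetonide and ring B is capped, so only the required methyl ether can form.

Step 9
Reactants: 18 5-[(E)-14-[3,5-bis(methoxymethoxy)phenyl]tetradec-8-enyl]-7-methoxy-2,2-dimethyl-1,3-benzodioxin-4-one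
Product: 19 2-[(E)-14-[3,5-bis(methoxymethoxy)phenyl]tetradec-8-enyl]-6-hydroxy-4-methoxybenzoic acid
Conditions: KOH, 1,4-dioxane/H2O, 80 °C; cold dilute HCl to pH 3
Reagents that add atoms: potassium hydroxide, [K+].[OH-]
Why: Saponification of an aryl ester–ketal: hydroxide adds to the lactone carbonyl and its oxygen stays in the carboxyl group, and the hemiketal collapses to acetone and the phenoxide. An alcohol-free medium avoids a hindered alkyl ester, and the acetals and the alkene are stable to alkali.

Step 10
Reactants: 19 2-[(E)-14-[3,5-bis(methoxymethoxy)phenyl]tetradec-8-enyl]-6-hydroxy-4-methoxybenzoic acid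
Product: 20 3-[(E)-14-[3,5-bis(methoxymethoxy)phenyl]tetradec-8-enyl]-5-methoxyphenol
Conditions: DMF, 130 °C, argon
Reagents that add atoms: none
Why: Thermal protodecarboxylation of an ortho-hydroxybenzoic acid through ipso protonation (keto tautomer); the carboxyl-bearing carbon is activated by the ortho hydroxyl and para methoxyl and crowded by the ortho chain, as in orsellinic-type and cannabinoid acids, which lose the carboxyl group readily on heating.

Step 11
Reactants: 20 3-[(E)-14-[3,5-bis(methoxymethoxy)phenyl]tetradec-8-enyl]-5-methoxyphenol
Product: 21 5-[(E)-14-(3-hydroxy-5-methoxyphenyl)tetradec-6-enyl]benzene-1,3-diol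
Conditions: HCl (cat.), MeOH, 50 °C
Reagents that add atoms: none
Why: Acid-catalysed acetal exchange; methanol traps the one-carbon fragment as its dimethyl acetal so that it cannot condense with the resorcinol rings, and the methyl ether and the isolated E alkene are inert to dilute methanolic acid.

## Compound list

1 | 5-bromobenzene-1,3-diol | Oc1cc(O)cc(Br)c1 | starting material
2 | 1-bromo-3,5-bis(methoxymethoxy)benzene | COCOc1cc(Br)cc(OCOC)c1 | intermediate
3 | 5-bromopent-1-ene | C=CCCCBr | starting material
4 | 9-(5-bromopentyl)-9-borabicyclo[3.3.1]nonane | BrCCCCCB1C2CCCC1CCC2 | intermediate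
5 | 1-(5-bromopentyl)-3,5-bis(methoxymethoxy)benzene | COCOc1cc(CCCCCBr)cc(OCOC)c1 | intermediate
6 | dec-9-ynoic acid | C#CCCCCCCCC(=O)O | starting material
7 | dilithium salt of dec-9-ynoic acid, deprotonated at the carboxyl group and at the alkyne terminus | [Li+].[Li+].[C-]#CCCCCCCCC(=O)[O-] | intermediate
8 | 15-[3,5-bis(methoxymethoxy)phenyl]pentadec-9-ynoic acid | COCOc1cc(CCCCCC#CCCCCCCCC(=O)O)cc(OCOC)c1 | intermediate
9 | (E)-15-[3,5-bis(methoxymethoxy)phenyl]pentadec-9-enoic acid | COCOc1cc(CCCCC/C=C/CCCCCCCC(=O)O)cc(OCOC)c1 | intermediate
10 | 2,2,6-trimethyl-1,3-dioxin-4-one | CC1=CC(=O)OC(C)(C)O1 | starting material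
11 | lithium 2,2-dimethyl-6-methylidene-1,3-dioxin-4-olate (dienolate of 10) | [Li+].C=C1C=C([O-])OC(C)(C)O1 | intermediate
12 | 2,2-dimethyl-6-(2-oxopropyl)-1,3-dioxin-4-one | CC(=O)CC1=CC(=O)OC(C)(C)O1 | intermediate
13 | 1-[(E)-15-[3,5-bis(methoxymethoxy)phenyl]pentadec-9-enoyl]imidazole | COCOc1cc(CCCCC/C=C/CCCCCCCC(=O)n2ccnc2)cc(OCOC)c1 | intermediate
14 | dilithium dianion of 12, deprotonated at the ring-bound methylene and at the methyl group (bis-enolate) | [Li+].[Li+].C=C([O-])C=C1C=C([O-])OC(C)(C)O1 | intermediate
15 | 6-[(E)-18-[3,5-bis(methoxymethoxy)phenyl]-2,4-dioxooctadec-12-enyl]-2,2-dimethyl-1,3-dioxin-4-one | CC1(C)OC(=O)C=C(CC(=O)CC(=O)CCCCCCC/C=C/CCCCCc2cc(OCOC)cc(OCOC)c2)O1 | intermediate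
16 | racemic 5-[(E)-14-[3,5-bis(methoxymethoxy)phenyl]tetradec-8-enyl]-5-hydroxy-2,2-dimethyl-6,8-dihydro-5H-1,3-benzodioxine-4,7-dione | CC1(C)OC(=O)C2=C(O1)CC(=O)CC2(O)CCCCCCC/C=C/CCCCCc1cc(OCOC)cc(OCOC)c1 | intermediate
17 | 5-[(E)-14-[3,5-bis(methoxymethoxy)phenyl]tetradec-8-enyl]-7-hydroxy-2,2-dimethyl-1,3-benzodioxin-4-one | CC1(C)OC(=O)c2c(CCCCCCC/C=C/CCCCCc3cc(OCOC)cc(OCOC)c3)cc(O)cc2O1 | intermediate
18 | 5-[(E)-14-[3,5-bis(methoxymethoxy)phenyl]tetradec-8-enyl]-7-methoxy-2,2-dimethyl-1,3-benzodioxin-4-one | CC1(C)OC(=O)c2c(CCCCCCC/C=C/CCCCCc3cc(OCOC)cc(OCOC)c3)cc(OC)cc2O1 | intermediate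
19 | 2-[(E)-14-[3,5-bis(methoxymethoxy)phenyl]tetradec-8-enyl]-6-hydroxy-4-methoxybenzoic acid | COc1cc(O)c(C(=O)O)c(CCCCCCC/C=C/CCCCCc2cc(OCOC)cc(OCOC)c2)c1 | intermediate
20 | 3-[(E)-14-[3,5-bis(methoxymethoxy)phenyl]tetradec-8-enyl]-5-methoxyphenol | COc1cc(O)cc(CCCCCCC/C=C/CCCCCc2cc(OCOC)cc(OCOC)c2)c1 | intermediate
21 | 5-[(E)-14-(3-hydroxy-5-methoxyphenyl)tetradec-6-enyl]benzene-1,3-diol | COc1cc(O)cc(CCCCCCC/C=C/CCCCCc2cc(O)cc(O)c2)c1 | target

## Step count and risks

Total: 11 steps. Longest linear sequence: 10 steps (steps 1 to 4 and 6 to 11, from 1 to 21); step 5 is a one-step branch.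

Step 7 (key step). Most likely to go wrong: the closure may stall at the aldol stage with incomplete dehydration, or 15 may be diverted before it cyclizes, by O-cyclization or by cycloreversion of the dioxinone on warming during handling, because diketo-dioxinones are labile. Fallback: setting out from 15, the dioxinone would be opened first. Heating in toluene with methanol releases acetone and traps the acylketene as methyl (E)-21-[3,5-bis(methoxymethoxy)phenyl]-3,5,7-trioxohenicos-15-enoate F1. Cs2CO3 in methanol followed by acetic acid would close and aromatize the open chain to methyl 2-[(E)-14-[3,5-bis(methoxymethoxy)phenyl]tetradec-8-enyl]-4,6-dihydroxybenzoate F2. The hydroxyl para to the ester, the only one not hydrogen-bonded to the carbonyl, would be methylated (MeI, K2CO3, acetone) to methyl 2-[(E)-14-[3,5-bis(methoxymethoxy)phenyl]tetradec-8-enyl]-6-hydroxy-4-methoxybenzoate F3. KOH in aqueous DMSO would then return the route at acid 19.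

Step 6. Most likely to go wrong: proton transfer from the released imidazole and from the acidic product may quench the dianion faster than it is acylated, and O-acylation or premature cyclization of the product enolate may lower the conversion. Fallback: a soft-enolization route that sets out from dienolate 11 (made from 10) and acid 9. 11 would be acylated with allyl malonyl chloride to allyl 4-(2,2-dimethyl-4-oxo-1,3-dioxin-6-yl)-3-oxobutanoate F4. 9 would be converted under neutral conditions with 1-chloro-N,N,2-trimethylprop-1-en-1-amine into (E)-15-[3,5-bis(methoxymethoxy)phenyl]pentadec-9-enoyl chloride F5. MgCl2 and pyridine in CH2Cl2 would enolize F4 and bring about C-acylation by F5 to allyl 2-[(E)-15-[3,5-bis(methoxymethoxy)phenyl]pentadec-9-enoyl]-4-(2,2-dimethyl-4-oxo-1,3-dioxin-6-yl)-3-oxobutanoate F6. Pd(PPh3)4 with morpholine would remove the allyl ester with loss of CO2 and rejoin the route at 15.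

Step 4. Most likely to go wrong: electron transfer to ring B, leading to partial ring reduction or reductive loss of an acetal group, or over-reduction during the quench. Fallback: the order is changed so that no arene is present in the dissolving-metal step. Setting out from dianion 7 (made from 6) and bromide 3, alkylation would give pentadec-14-en-9-ynoic acid F7, and Li in liquid NH3 would give (9E)-pentadeca-9,14-dienoic acid F8, the terminal alkene being inert. MeI and K2CO3 in DMF would give methyl (9E)-pentadeca-9,14-dienoate F9. 9-BBN would hydroborate only the terminal alkene to methyl (E)-15-(9-borabicyclo[3.3.1]nonan-9-yl)pentadec-9-enoate F10, which would be coupled with aryl bromide 2 (PdCl2(dppf), K3PO4) to methyl (E)-15-[3,5-bis(methoxymethoxy)phenyl]pentadec-9-enoate F11. LiOH in aqueous THF would return the route at acid 9. This order also makes step 2 unnecessary.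

Step 2. Most likely to go wrong: loss of the primary bromide by hydrolysis or elimination in the basic aqueous medium, or its slow oxidative addition leading to oligomers, and protodeboronation of the borane. Fallback: setting out from 2, Sonogashira coupling with pent-4-yn-1-ol (PdCl2(PPh3)2, CuI, Et3N) would give 5-[3,5-bis(methoxymethoxy)phenyl]pent-4-yn-1-ol F12. Hydrogenation over Pd/C, harmless at this stage because no alkene is present yet, would give 5-[3,5-bis(methoxymethoxy)phenyl]pentan-1-ol F13. Appel bromination (CBr4, PPh3) would return the route at bromide 5.

## Further compounds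

F1 | step 7 | methyl (E)-21-[3,5-bis(methoxymethoxy)phenyl]-3,5,7-trioxohenicos-15-enoate | COC(=O)CC(=O)CC(=O)CC(=O)CCCCCCC/C=C/CCCCCc1cc(OCOC)cc(OCOC)c1
F2 | step 7 | methyl 2-[(E)-14-[3,5-bis(methoxymethoxy)phenyl]tetradec-8-enyl]-4,6-dihydroxybenzoate | COC(=O)c1c(O)cc(O)cc1CCCCCCC/C=C/CCCCCc1cc(OCOC)cc(OCOC)c1
F3 | step 7 | methyl 2-[(E)-14-[3,5-bis(methoxymethoxy)phenyl]tetradec-8-enyl]-6-hydroxy-4-methoxybenzoate | COC(=O)c1c(O)cc(OC)cc1CCCCCCC/C=C/CCCCCc1cc(OCOC)cc(OCOC)c1
F4 | step 6 | allyl 4-(2,2-dimethyl-4-oxo-1,3-dioxin-6-yl)-3-oxobutanoate | C=CCOC(=O)CC(=O)CC1=CC(=O)OC(C)(C)O1
F5 | step 6 | (E)-15-[3,5-bis(methoxymethoxy)phenyl]pentadec-9-enoyl chloride | COCOc1cc(CCCCC/C=C/CCCCCCCC(=O)Cl)cc(OCOC)c1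
F6 | step 6 | allyl 2-[(E)-15-[3,5-bis(methoxymethoxy)phenyl]pentadec-9-enoyl]-4-(2,2-dimethyl-4-oxo-1,3-dioxin-6-yl)-3-oxobutanoate | C=CCOC(=O)C(C(=O)CCCCCCC/C=C/CCCCCc1cc(OCOC)cc(OCOC)c1)C(=O)CC1=CC(=O)OC(C)(C)O1
F7 | step 4 | pentadec-14-en-9-ynoic acid | C=CCCCC#CCCCCCCCC(=O)O
F8 | step 4 | (9E)-pentadeca-9,14-dienoic acid | C=CCCC/C=C/CCCCCCCC(=O)O
F9 | step 4 | methyl (9E)-pentadeca-9,14-dienoate | C=CCCC/C=C/CCCCCCCC(=O)OC
F10 | step 4 | methyl (E)-15-(9-borabicyclo[3.3.1]nonan-9-yl)pentadec-9-enoate | COC(=O)CCCCCCC/C=C/CCCCCB1C2CCCC1CCC2
F11 | step 4 | methyl (E)-15-[3,5-bis(methoxymethoxy)phenyl]pentadec-9-enoate | COCOc1cc(CCCCC/C=C/CCCCCCCC(=O)OC)cc(OCOC)c1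
F12 | step 2 | 5-[3,5-bis(methoxymethoxy)phenyl]pent-4-yn-1-ol | COCOc1cc(C#CCCCO)cc(OCOC)c1
F13 | step 2 | 5-[3,5-bis(methoxymethoxy)phenyl]pentan-1-ol | COCOc1cc(CCCCCO)cc(OCOC)c1
A1 | alternative 1 | 1-[14-[3,5-bis(methoxymethoxy)phenyl]tetradec-8-ynyl]-3-methoxy-5-(methoxymethoxy)benzene | COCOc1cc(OC)cc(CCCCCCCC#CCCCCCc2cc(OCOC)cc(OCOC)c2)c1
A2 | alternative 1 | 1-(7-bromoheptyl)-3-methoxy-5-(methoxymethoxy)benzene | COCOc1cc(OC)cc(CCCCCCCBr)c1
A3 | alternative 1 | acetylene | C#C
A4 | alternative 2 | 5-[(E)-14-(3-hydroxy-5-methoxyphenyl)tetradec-6-enyl]cyclohexane-1,3-dione | O=C1CC(=O)CC(CCCCC/C=C/CCCCCCCc2cc(OC)cc(O)c2)C1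
A5 | alternative 2 | (3E,10E)-18-(3-hydroxy-5-methoxyphenyl)octadeca-3,10-dien-2-one | CC(=O)/C=C/CCCCC/C=C/CCCCCCCc1cc(OC)cc(O)c1
A6 | alternative 2 | dimethyl malonate | COC(=O)CC(=O)OC
A7 | alternative 3 | 3-[(E)-14-[3,5-bis(triisopropylsilyloxy)phenyl]tetradec-8-enyl]-5-methoxyphenol | COc1cc(O)cc(CCCCCCC/C=C/CCCCCc2cc(O[Si](C(C)C)(C(C)C)C(C)C)cc(O[Si](C(C)C)(C(C)C)C(C)C)c2)c1
A8 | alternative 3 | 3-[(E)-14-[3,5-bis(triisopropylsilyloxy)phenyl]tetradec-8-enyl]cyclobut-2-en-1-one | O=C1C=C(CCCCCCC/C=C/CCCCCc2cc(O[Si](C(C)C)(C(C)C)C(C)C)cc(O[Si](C(C)C)(C(C)C)C(C)C)c2)C1
A9 | alternative 3 | methoxyethyne | COC#C
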